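**Strategy**

The pyran ring is closed through its C3–C4 bond by ring contraction. C4 carries the hydroxyl and C3 the B-ring aryl, so both carbons are benzylic; in a (3S)-3-aryl-2,3-dihydro-5H-1,4-benzodioxepine the future 4-OH oxygen sits in the ring between them. A [1,2]-Wittig rearrangement of this seven-membered benzyl ether forms C3–C4, expels the oxygen as the C4 carbinol and relays the C3 configuration, set by asymmetric transfer hydrogenation, into the trans-3,4 pair in one operation. The precursor is assembled from a salicylaldehyde (A-ring) and a phenacyl bromide whose hydroquinone is masked as a bis-TIPS ether, removable by fluoride without acid.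

Key step: step 8

Remark: the target SMILES is read as (3S,4R), i.e. 3-aryl and 4-OH trans. 2,3,4-Trimethoxyphenol and 1-(2-hydroxy-3,4-dimethoxyphenyl)ethanone are taken as catalogue compounds. Acid is avoided after step 8 because a 2'-hydroxy-isoflavan-4-ol would cyclise to a pterocarpan.

**Route**

Step 1
Reactants: 1 2,3,4-trimethoxyphenol
Product: 2 2-hydroxy-3,4,5-trimethoxybenzaldehyde
Conditions: MgCl2, Et3N, (CH2O)n, MeCN, reflux
Reagents that add atoms: paraformaldehyde (formaldehyde), C=O
Why: Magnesium-phenoxide-directed ortho-formylation (Casnati–Skattebøl) should go to the only free ortho position, with a second formaldehyde acting as hydride acceptor.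

Step 2
Reactants: 3 1-(2-hydroxy-3,4-dimethoxyphenyl)ethanone
Product: 5 1-(2,5-dihydroxy-3,4-dimethoxyphenyl)ethanone, via aryl potassium sulfate 4 (not isolated)
Conditions: K2S2O8, aq NaOH, 0 °C → rt; then aq HCl, 80 °C
Reagents that add atoms: potassium peroxodisulfate, [K+].[K+].[O-]S(=O)(=O)OOS(=O)(=O)[O-]
Why: Elbs persulfate oxidation should attack the phenoxide at the free para position (C5) and the aryl sulfate is hydrolysed by acid to the hydroquinone.

Step 3
Reactants: 5 1-(2,5-dihydroxy-3,4-dimethoxyphenyl)ethanone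
Product: 6 1-[3,4-dimethoxy-2,5-bis(triisopropylsilyloxy)phenyl]ethanone
Conditions: TIPSOTf, 2,6-lutidine, CH2Cl2, 0 °C → rt
Reagents that add atoms: triisopropylsilyl triflate, CC(C)[Si](C(C)C)(C(C)C)OS(=O)(=O)C(F)(F)F
Why: Silyl triflate silylation should be forceful enough for the hydrogen-bonded, doubly flanked 2-OH, and TIPS ethers survive base and alkyllithium and leave with fluoride.

Step 4
Reactants: 6 1-[3,4-dimethoxy-2,5-bis(triisopropylsilyloxy)phenyl]ethanone
Product: 8 2-bromo-1-[3,4-dimethoxy-2,5-bis(triisopropylsilyloxy)phenyl]ethanone, via TMS enol ether 7 (not isolated)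
Conditions: TMSOTf, Et3N, CH2Cl2, 0 °C; then NBS, THF, 0 °C
Reagents that add atoms: N-bromosuccinimide, O=C1CCC(=O)N1Br
Why: Soft enolisation to the silyl enol ether followed by electrophilic bromination should direct bromine to the α-carbon and not to the electron-rich ring, and it avoids a free enolate next to the ortho silyl ether.

Step 5
Reactants: 2 2-hydroxy-3,4,5-trimethoxybenzaldehyde; 8 2-bromo-1-[3,4-dimethoxy-2,5-bis(triisopropylsilyloxy)phenyl]ethanone
Product: 9 2-{2-[3,4-dimethoxy-2,5-bis(triisopropylsilyloxy)phenyl]-2-oxoethoxy}-3,4,5-trimethoxybenzaldehyde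
Conditions: K2CO3, acetone, rt
Reagents that add atoms: none
Why: Williamson alkylation of the phenoxide by the phenacyl bromide (SN2) should form the O1–C2 ether bond; room temperature is chosen to hold back aldol closure onto the formyl group.

Step 6
Reactants: 9 2-{2-[3,4-dimethoxy-2,5-bis(triisopropylsilyloxy)phenyl]-2-oxoethoxy}-3,4,5-trimethoxybenzaldehyde
Product: 10 (1S)-1-[3,4-dimethoxy-2,5-bis(triisopropylsilyloxy)phenyl]-2-[2-(hydroxymethyl)-4,5,6-trimethoxyphenoxy]ethan-1-ol
Conditions: RuCl(p-cymene)[(R,R)-TsDPEN] (2 mol%), HCO2H/Et3N (5:2), EtOAc, 30 °C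
Reagents that add atoms: none
Why: Noyori asymmetric transfer hydrogenation should reduce the aldehyde to the benzylic alcohol and the α-aryloxy aryl ketone to the carbinol in one pot; the (R,R)-catalyst delivers hydride to the ketone face fixed by the arene CH/π contact with the aryl group, which corresponds to (S) here because CH2OAr outranks aryl.

Step 7
Reactants: 10 (1S)-1-[3,4-dimethoxy-2,5-bis(triisopropylsilyloxy)phenyl]-2-[2-(hydroxymethyl)-4,5,6-trimethoxyphenoxy]ethan-1-ol
Product: 12 (3S)-3-[3,4-dimethoxy-2,5-bis(triisopropylsilyloxy)phenyl]-7,8,9-trimethoxy-2,3-dihydro-5H-1,4-benzodioxepine, via primary benzylic mesylate 11 (not isolated)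
Conditions: Ms2O, iPr2NEt, CH2Cl2 (0.01 M), −40 → 0 °C
Reagents that add atoms: none
Why: The unhindered primary alcohol should be sulfonylated selectively, and the resulting 2,4-dialkoxybenzyl mesylate is captured by the neutral secondary hydroxyl (7-exo-tet etherification); the carbinol C–O bond is not broken, so its configuration is retained, and no alkoxide is formed that could take the ortho silyl group.

Step 8
Reactants: 12 (3S)-3-[3,4-dimethoxy-2,5-bis(triisopropylsilyloxy)phenyl]-7,8,9-trimethoxy-2,3-dihydro-5H-1,4-benzodioxepine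
Product: 15 (3S,4R)-3-[3,4-dimethoxy-2,5-bis(triisopropylsilyloxy)phenyl]-6,7,8-trimethoxychroman-4-ol, via C5-lithiated dioxepine 13 (not isolated), via lithium 4-alkoxide 14 (not isolated)
Conditions: s-BuLi, THF, −78 → −20 °C; then aq NH4Cl
Reagents that add atoms: none
Why: s-BuLi removes a proton from the C5 methylene (benzylic to the A-ring and α to O4); the C3–O4 bond of this α-alkoxy organolithium then homolyses to a tethered ketyl/benzylic radical pair, and C5–C3 recombination turns O4 into the exocyclic C4 alkoxide, so the seven-membered dioxepine becomes the six-membered pyran ([1,2]-Wittig rearrangement, known as a ring contraction of benzo-fused cyclic benzyl ethers). The pyran ring closes by recombination of the two radical centres held 1,6 by the A-ring–O1–C2 tether, formally a 1,2-shift of C3 from oxygen to carbon. C3 should keep its configuration because the benzylic radical is recaptured on the face that O4 has just left before it can rotate (retention at the migrating carbon, S to S). The new C4 centre is set relative to C3 in the recombination, where the half-chair with the solvated O–Li and the bulky aryl both pseudo-equatorial should be favoured, giving the 3,4-trans (4R) carbinol. The step needs lithiation at C5 and not at C3–H, which would lead to β-elimination of the aryloxide or to the tertiary alcohol; the secondary C5–H2 is unhindered, whereas C3–H is tertiary and shielded by the ortho-OTIPS group, which also twists the B-ring out of the alignment needed for benzylic acidity.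

Step 9
Reactants: 15 (3S,4R)-3-[3,4-dimethoxy-2,5-bis(triisopropylsilyloxy)phenyl]-6,7,8-trimethoxychroman-4-ol
Product: 16 (3S,4R)-3-(2,5-dihydroxy-3,4-dimethoxyphenyl)-6,7,8-trimethoxychroman-4-ol
Conditions: TBAF, AcOH, THF, 0 °C, Ar; aq Na2S2O4 work-up
Reagents that add atoms: none
Why: Buffered fluoride desilylation should free both phenols without acid and would also remove a silyl group that had shifted to the C4 oxygen in step 8; exclusion of air and a dithionite wash keep the hydroquinone from oxidising.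

**Compound list**

1 | 2,3,4-trimethoxyphenol | COc1ccc(O)c(OC)c1OC | starting material
2 | 2-hydroxy-3,4,5-trimethoxybenzaldehyde | COc1cc(C=O)c(O)c(OC)c1OC | intermediate
3 | 1-(2-hydroxy-3,4-dimethoxyphenyl)ethanone | CC(=O)c1ccc(OC)c(OC)c1O | starting material
4 | potassium 5-acetyl-4-hydroxy-2,3-dimethoxyphenyl sulfate (not isolated) | CC(=O)c1cc(OS(=O)(=O)[O-])c(OC)c(OC)c1O.[K+] | intermediate
5 | 1-(2,5-dihydroxy-3,4-dimethoxyphenyl)ethanone | CC(=O)c1cc(O)c(OC)c(OC)c1O | intermediate
6 | 1-[3,4-dimethoxy-2,5-bis(triisopropylsilyloxy)phenyl]ethanone | CC(=O)c1cc(O[Si](C(C)C)(C(C)C)C(C)C)c(OC)c(OC)c1O[Si](C(C)C)(C(C)C)C(C)C | intermediate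
7 | trimethylsilyl enol ether of 6 (not isolated) | C=C(O[Si](C)(C)C)c1cc(O[Si](C(C)C)(C(C)C)C(C)C)c(OC)c(OC)c1O[Si](C(C)C)(C(C)C)C(C)C | intermediate
8 | 2-bromo-1-[3,4-dimethoxy-2,5-bis(triisopropylsilyloxy)phenyl]ethanone | BrCC(=O)c1cc(O[Si](C(C)C)(C(C)C)C(C)C)c(OC)c(OC)c1O[Si](C(C)C)(C(C)C)C(C)C | intermediate
9 | 2-{2-[3,4-dimethoxy-2,5-bis(triisopropylsilyloxy)phenyl]-2-oxoethoxy}-3,4,5-trimethoxybenzaldehyde | COc1cc(C=O)c(OCC(=O)c2cc(O[Si](C(C)C)(C(C)C)C(C)C)c(OC)c(OC)c2O[Si](C(C)C)(C(C)C)C(C)C)c(OC)c1OC | intermediate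
10 | (1S)-1-[3,4-dimethoxy-2,5-bis(triisopropylsilyloxy)phenyl]-2-[2-(hydroxymethyl)-4,5,6-trimethoxyphenoxy]ethan-1-ol | COc1cc(CO)c(OC[C@@H](O)c2cc(O[Si](C(C)C)(C(C)C)C(C)C)c(OC)c(OC)c2O[Si](C(C)C)(C(C)C)C(C)C)c(OC)c1OC | intermediate
11 | 2-{(2S)-2-[3,4-dimethoxy-2,5-bis(triisopropylsilyloxy)phenyl]-2-hydroxyethoxy}-3,4,5-trimethoxybenzyl methanesulfonate (not isolated) | COc1cc(COS(C)(=O)=O)c(OC[C@@H](O)c2cc(O[Si](C(C)C)(C(C)C)C(C)C)c(OC)c(OC)c2O[Si](C(C)C)(C(C)C)C(C)C)c(OC)c1OC | intermediate
12 | (3S)-3-[3,4-dimethoxy-2,5-bis(triisopropylsilyloxy)phenyl]-7,8,9-trimethoxy-2,3-dihydro-5H-1,4-benzodioxepine | COc1cc2c(c(OC)c1OC)OC[C@H](c1cc(O[Si](C(C)C)(C(C)C)C(C)C)c(OC)c(OC)c1O[Si](C(C)C)(C(C)C)C(C)C)OC2 | intermediate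
13 | 5-lithio derivative of 12 (not isolated) | COc1cc2c(c(OC)c1OC)OC[C@H](c1cc(O[Si](C(C)C)(C(C)C)C(C)C)c(OC)c(OC)c1O[Si](C(C)C)(C(C)C)C(C)C)OC2[Li] | intermediate
14 | lithium alkoxide of 15 (not isolated) | COc1cc2c(c(OC)c1OC)OC[C@H](c1cc(O[Si](C(C)C)(C(C)C)C(C)C)c(OC)c(OC)c1O[Si](C(C)C)(C(C)C)C(C)C)[C@H]2O[Li] | intermediate
15 | (3S,4R)-3-[3,4-dimethoxy-2,5-bis(triisopropylsilyloxy)phenyl]-6,7,8-trimethoxychroman-4-ol | COc1cc2c(c(OC)c1OC)OC[C@H](c1cc(O[Si](C(C)C)(C(C)C)C(C)C)c(OC)c(OC)c1O[Si](C(C)C)(C(C)C)C(C)C)[C@H]2O | intermediate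
16 | (3S,4R)-3-(2,5-dihydroxy-3,4-dimethoxyphenyl)-6,7,8-trimethoxychroman-4-ol | COc1cc2c(c(OC)c1OC)OC[C@H](c1cc(O)c(OC)c(OC)c1O)[C@H]2O | target

**Count**

Total steps: 9. Longest linear sequence: 8 (steps 2 to 9, from 3 to 16).

**Steps most likely to fail**

1. Step 8. Lithiation may occur at C3–H or on a ring instead of at C5, leading to β-elimination of the aryloxide. The benzylic radical may rotate before recombination, eroding the C3 configuration. Facial selectivity at C4 may be poor, giving cis as well as trans carbinol. Fallback: it sets out from keto aldehyde 9 and comes back at 15, bypassing steps 6 to 8. Intramolecular McMurry coupling of the two carbonyl groups (TiCl4, Zn, pyridine, THF, reflux) should give 3-[3,4-dimethoxy-2,5-bis(triisopropylsilyloxy)phenyl]-6,7,8-trimethoxy-2H-chromene F1. Hydroboration with monoisopinocampheylborane prepared from (+)-α-pinene (THF, −25 °C) should place boron at C4 and hydrogen at C3 on the same face to give the (isopinocampheyl)(isoflavan-4-yl)borane F2. Oxidation with retention (NaBO3·4H2O, THF/H2O) then gives 15. Syn addition fixes the trans relationship, and the (3S,4R) sense is the one expected by analogy with 1-arylcycloalkenes.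

2. Step 7. The readily ionised benzylic mesylate may react intermolecularly and oligomerise instead of closing the seven-membered ring, and sulfonylation or ionisation at the secondary carbinol would erode the enantiomeric purity. Fallback: it sets out from diol 10 and comes back at 12. Chemoselective oxidation of the primary benzylic alcohol (TEMPO cat., PhI(OAc)2, CH2Cl2) should give (S)-hydroxy aldehyde F3, in equilibrium with its lactol. Reductive etherification (Et3SiH, cat. TMSOTf, CH2Cl2, −78 °C) then closes O4–C5 through the aryl-stabilised oxocarbenium ion without touching the carbinol C–O bond.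

3. Step 5. Under base the phenacyl ether may condense onto the ortho-formyl group (Rap–Stoermer-type aldol closure to a 2-aroylbenzofuran), and alkylation of the hindered phenol may be slow enough to let this compete. Fallback: it sets out from aldehyde 2 and comes back at 10. Reduction with NaBH4 (MeOH, 0 °C) should give 6-(hydroxymethyl)-2,3,4-trimethoxyphenol F4. Its phenoxide is alkylated with 8 (K2CO3, acetone, rt) to 1-[3,4-dimethoxy-2,5-bis(triisopropylsilyloxy)phenyl]-2-[2-(hydroxymethyl)-4,5,6-trimethoxyphenoxy]ethanone F5, which has no formyl group to condense with. Transfer hydrogenation under the conditions of step 6 then reduces the ketone alone to 10.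

**Further compounds**

F1 | step 8 | 3-[3,4-dimethoxy-2,5-bis(triisopropylsilyloxy)phenyl]-6,7,8-trimethoxy-2H-chromene | COc1cc2c(c(OC)c1OC)OCC(c1cc(O[Si](C(C)C)(C(C)C)C(C)C)c(OC)c(OC)c1O[Si](C(C)C)(C(C)C)C(C)C)=C2
F2 | step 8 | (isopinocampheyl)[(3S,4R)-3-[3,4-dimethoxy-2,5-bis(triisopropylsilyloxy)phenyl]-6,7,8-trimethoxychroman-4-yl]borane | C[C@H]1[C@H](B[C@H]3c4cc(OC)c(OC)c(OC)c4OC[C@@H]3c5cc(O[Si](C(C)C)(C(C)C)C(C)C)c(OC)c(OC)c5O[Si](C(C)C)(C(C)C)C(C)C)C[C@@H]2C[C@H]1C2(C)C
F3 | step 7 | 2-{(2S)-2-[3,4-dimethoxy-2,5-bis(triisopropylsilyloxy)phenyl]-2-hydroxyethoxy}-3,4,5-trimethoxybenzaldehyde | COc1cc(C=O)c(OC[C@@H](O)c2cc(O[Si](C(C)C)(C(C)C)C(C)C)c(OC)c(OC)c2O[Si](C(C)C)(C(C)C)C(C)C)c(OC)c1OC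
F4 | step 5 | 6-(hydroxymethyl)-2,3,4-trimethoxyphenol | COc1cc(CO)c(O)c(OC)c1OC
F5 | step 5 | 1-[3,4-dimethoxy-2,5-bis(triisopropylsilyloxy)phenyl]-2-[2-(hydroxymethyl)-4,5,6-trimethoxyphenoxy]ethanone | COc1cc(CO)c(OCC(=O)c2cc(O[Si](C(C)C)(C(C)C)C(C)C)c(OC)c(OC)c2O[Si](C(C)C)(C(C)C)C(C)C)c(OC)c1OC
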